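**Retrosynthetic overview**
1. The target is the dehydro-dimer of (E)-methyl isoeugenol 1 (2 × C11H14O2 − H2), so every carbon comes from 1.
2. Last ring: one-electron oxidation of the all-trans cyclobutane 2 opens it to the 8–8′-linked radical cation 3. Its benzylic cation closes onto the second veratryl ring (C1–C8a bond), and radical 4 loses a hydrogen atom to give the C3=C4 bond of target 5.
3. 2 comes from head-to-head radical-cation [2+2] dimerisation of two molecules of 1 under a chiral counteranion; this fixes the two methyl-bearing stereocentres.
4. Ring order: the four-membered ring first (a store for the 8–8′ bond and its configuration), then the six-membered carbocycle by oxidative ring expansion. C1 is set from C2 during the closure.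

Assumption: 1 is bought as the ≥98% E grade, and because the sense of induction of the chiral anion cannot be predicted with certainty, the antipode that gives (1S,2S,3R,4R)-2 is chosen after a first run.

**Step 1**
Reactants: 1 (E)-methyl isoeugenol (two molecules)
Product: 2 (1S,2S,3R,4R)-1,2-bis(3,4-dimethoxyphenyl)-3,4-dimethylcyclobutane
Conditions: 9-mesitylthioxanthylium salt of a confined chiral imidodiphosphorimidate (IDPi) anion (BINOL backbones with 3,3′-aryl groups, N-triflyl core; 2 mol%), CH2Cl2 (0.1 M), −90 °C, green LEDs, Ar
Reagents that add atoms: none
Why: Radical-cation (hole-catalysed) [2+2] cycloaddition under asymmetric counteranion-directed photoredox catalysis: the racemic head-to-head dimerisation of 1 to the all-trans cyclobutane is established, and here the radical cation of 1 has the chiral anion as its only counterion, so the anion pocket selects the alkene faces when the bond between the two methyl-bearing carbons forms (both R), while the E geometry and stepwise closure place all four substituents trans (aryl-bearing carbons both S).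

**Step 2**
Reactants: 2 (1S,2S,3R,4R)-1,2-bis(3,4-dimethoxyphenyl)-3,4-dimethylcyclobutane
Product: 5 (1R,2S)-1-(3,4-dimethoxyphenyl)-6,7-dimethoxy-2,3-dimethyl-1,2-dihydronaphthalene, via ring-opened radical cation 3 (not isolated), via tetralinyl radical 4 (not isolated)
Conditions: 9-mesityl-10-methylacridinium tetrafluoroborate (5 mol%), Co(dmgH)2(py)Cl (5 mol%), ClCH2CH2Cl (2 mM), 0 °C, blue LEDs, Ar; stop near 60% conversion and recycle 2
Reagents that add atoms: none
Why: Proposed new method: oxidation of 2 by the excited acridinium cleaves the weak, strained ArCH–CHAr bond to the distonic radical cation 3 (the open 8–8′ dimer of the proposed biogenesis) without touching the methyl-bearing centres, the benzylic cation then alkylates the other ring para to a methoxy group through an all-equatorial chair (intramolecular Friedel–Crafts closure, aryl trans to the neighbouring methyl, so C1 = R under control of C2), proton loss gives radical 4, and divalent cobalt formed from the cobaloxime abstracts the C3 hydrogen atom to give the C3=C4 bond and, with the proton, H2; the closest known reaction types are the rearrangement of 1,2-diarylcyclobutane radical cations to 1-aryltetralin and 1-aryl-1,2-dihydronaphthalene skeletons under photoinduced electron transfer and the acceptorless photoredox–cobaloxime desaturation of benzylic radicals.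

Stereochemical bookkeeping: the surviving methyl-bearing carbon keeps its geometry from 2 to 5. Its descriptor changes from R (in 2 and 4) to S (C2 of 5) only because the CIP ranking of its two ring neighbours reverses once the adjacent carbon becomes sp2. The other methyl-bearing centre is destroyed when C3 becomes sp2, and because 2 is C2-symmetric either end may cyclise with the same result.

**Compound list**
1 | (E)-1,2-dimethoxy-4-(prop-1-en-1-yl)benzene ((E)-methyl isoeugenol) | C/C=C/c1ccc(OC)c(OC)c1 | starting material
2 | (1S,2S,3R,4R)-1,2-bis(3,4-dimethoxyphenyl)-3,4-dimethylcyclobutane (all-trans) | C[C@@H]1[C@@H](C)[C@H](c2ccc(OC)c(OC)c2)[C@H]1c3ccc(OC)c(OC)c3 | intermediate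
3 | (2S,3S)-1,4-bis(3,4-dimethoxyphenyl)-2,3-dimethylbutane-1,4-diyl radical cation (benzylic cation at one end, benzylic radical at the other) | COc1ccc([CH+][C@H](C)[C@@H](C)[CH]c2ccc(OC)c(OC)c2)cc1OC | intermediate
4 | (1R,2R,3S)-1-(3,4-dimethoxyphenyl)-6,7-dimethoxy-2,3-dimethyl-1,2,3,4-tetrahydronaphthalen-4-yl radical (locants as in 5; aryl, methyl, methyl all trans) | COc1ccc([C@@H]2c3cc(OC)c(OC)cc3[CH][C@H](C)[C@H]2C)cc1OC | intermediate
5 | (1R,2S)-1-(3,4-dimethoxyphenyl)-6,7-dimethoxy-2,3-dimethyl-1,2-dihydronaphthalene (aryl and C2 methyl trans) | COc1ccc([C@@H]2c3cc(OC)c(OC)cc3C=C(C)[C@H]2C)cc1OC | target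

**Total step count:** 2
**Longest linear sequence:** 2

**Steps most likely to fail** (the route has only two steps, so both are listed, the riskier first)

Step 2. Two things can go wrong. The opened radical cation 3 can lose its 8–8′ bond (retro-[2+2]) faster than it closes on the arene, returning 1; any 1 that re-dimerises without a chiral anion lowers the ee, which is why the reaction is run at 2 mM. Also, 5 is easier to oxidise than 2 and can be dehydrogenated further to the naphthalene, which is why the reaction is stopped at partial conversion. The fallback sets out from 2 and comes back at 5, and replaces the one-pot radical ring expansion by a polar two-stage sequence. Anodic oxidation of 2 in methanol (graphite anode, LiClO4, 2.2 F/mol, 0 °C) opens the cyclobutane, and the solvent captures both benzylic positions to give (2R,3R)-1,4-bis(3,4-dimethoxyphenyl)-1,4-dimethoxy-2,3-dimethylbutane F2, as a mixture of epimers at the two ether carbons that does not matter. Methanol at solvent concentration should trap the cation before fragmentation. Treatment of F2 with BF3·OEt2 in CH2Cl2 (−40 to 0 °C) ionises one benzylic ether and the cation closes on the other ring to give (1R,2S,3R)-1-(3,4-dimethoxyphenyl)-4,6,7-trimethoxy-2,3-dimethyl-1,2,3,4-tetrahydronaphthalene F3, which is not isolated. Loss of methanol from F3 gives 5, with the same trans-selective closure.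

Step 1. The enantioselectivity is untested for the homodimerisation of 1; a low ee, or slow turnover at −90 °C, is possible, and a modest ee may not be upgradable by crystallisation. The fallback sets out from 1 and comes back at 2, and obtains the stereochemistry by resolution instead of catalysis. Dimerisation of 1 with an achiral photooxidant (2,4,6-tris(4-methoxyphenyl)pyrylium tetrafluoroborate, acetone, −40 °C, blue LEDs) gives the racemic all-trans cyclobutane, that is 2 together with its enantiomer (1R,2R,3S,4S)-1,2-bis(3,4-dimethoxyphenyl)-3,4-dimethylcyclobutane F1. The two are separated by preparative chromatography on an amylose carbamate chiral phase, and 2 goes on to Step 2.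

**Further compounds**
F1 | step 1 | (1R,2R,3S,4S)-1,2-bis(3,4-dimethoxyphenyl)-3,4-dimethylcyclobutane | C[C@H]1[C@H](C)[C@@H](c2ccc(OC)c(OC)c2)[C@@H]1c3ccc(OC)c(OC)c3
F2 | step 2 | (2R,3R)-1,4-bis(3,4-dimethoxyphenyl)-1,4-dimethoxy-2,3-dimethylbutane (epimers at C1 and C4) | COc1ccc(C(OC)[C@H](C)[C@@H](C)C(OC)c2ccc(OC)c(OC)c2)cc1OC
F3 | step 2 | (1R,2S,3R)-1-(3,4-dimethoxyphenyl)-4,6,7-trimethoxy-2,3-dimethyl-1,2,3,4-tetrahydronaphthalene (epimers at C4) | COc1ccc([C@@H]2c3cc(OC)c(OC)cc3C(OC)[C@H](C)[C@H]2C)cc1OC
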